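The data are simulated for substances that don't exist; noise was put on by code.

1. The reading at 8.00 min in the theta run stopped me. Here is what I had, and what was asked:

| setting | theta | beta | birch | cedar | alder | maple |
|---|---|---|---|---|---|---|
| first end groups | 15 mM | 15 mM | 15 mM | 15 mM (fed, over 6.0 min) | 15 mM | 15 mM |
| second end groups | 13.5 mM | 13.5 mM | 13.5 mM (in portions, 4, over 6.0 min) | 13.5 mM | 13.5 mM (fed, over 6.0 min) | 13.5 mM |
| one-sided end groups | 0.15 mM | 0.22 mM | 0.150 mM | 0.150 mM | 0.150 mM | 0.150 mM |
| remark | run made earlier | run made earlier | first portion at the start, last at 6.0 min | all else is in the flask from the start; the feed brings no volume worth counting | all else is in the flask from the start; the feed brings no volume worth counting | everything together at the start |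
| time |  |  | 8.0 min | 8.0 min | 8.0 min | 8.0 min |

theta run (percent of the first end groups charged)

| time / min | side product / % | links / % | first end groups / % |
|---|---|---|---|
| 0.667 | 16.9 | 21.8 | 59.1 |
| 1.33 | 27.9 | 16.5 | 46.2 |
| 2.50 | 40.2 | 11.7 | 33.9 |
| 4.00 | 49.0 | 7.1 | 27.5 |
| 8.00 | 60.0 | 6.1 | 18.3 |

beta run (percent of the first end groups charged)

| time / s | side product / % | links / % | first end groups / % |
|---|---|---|---|
| 10.0 | 2.6 | 24.7 | 69.2 |
| 12.0 | 3.9 | 25.3 | 67.9 |
| 20.0 | 9.8 | 24.6 | 64.2 |
| 30.0 | 11.0 | 23.5 | 59.3 |
| 50.0 | 18.0 | 20.3 | 49.9 |

(each reading ± 1 percentage point)

- a species is counted by the first end groups in it: one side product counts as two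
- the numbers in the tables scatter with a standard deviation of 1 percentage point

- the flask with the highest amount of side product, in percent of the first end groups charged ("all alike" if they lie within 1.5 percentage points) (birch / cedar / alder / maple / all alike)
- final side product, as a percentage of the first end groups charged, in birch
- final side product, as a percentage of the first end groups charged, in cedar
- final side product, as a percentage of the first end groups charged, in alder
- final side product, as a percentage of the first end groups charged, in maple

2. Two numbers in the theta run seemed not to fit. From 4.00 min to 8.00 min, side product rose by 11 points, yet links fell by 1 point.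

3. First end groups fell by 9.2 points in that interval. So links and first end groups together gave up 10 points, close to the gain in side product. One side product counts as two, so I read it as a link plus a first end group. Links are then an intermediate, refilled as they drain.

4. I let a, l and o be first end groups, links and side product, as fractions of the first end groups charged, and wrote do/dt = a·l/τ.

5. The beta run, from 10.0 s to 50.0 s, gave τ = 0.580 min. I call τ the side-product clock: the time in which side product would gain the whole charge with a and l both held at one.

6. I tried it on the theta interval of step 2, a different run. The clock gave 11 points, against the 11 points read.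

7. So I ranked the flasks by a·l. I expected a feed of first end groups to lower both factors early in the run, and a feed of second end groups to lower l early in the run. That put cedar lowest.

8. The forecast gave 57% for birch, 47% for cedar, 56% for alder and 60% for maple, with maple highest. Its ground for cedar was “Feeding first end groups (cedar) keeps A low”.

9. The flasks gave 56.1% in birch, 45.4% in cedar, 55.9% in alder and 61.6% in maple, so maple stood highest, as forecast.

    first end groups + second end groups ⇌ links (K = 51.0 M⁻¹, k = 4.48 M⁻¹ s⁻¹)
    first end groups + one-sided end groups → capped ends (k = 168 M⁻¹ s⁻¹)
    first end groups + links → side product (k = 0.986 M⁻¹ s⁻¹)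
    links ⇌ isomer of the product (K = 1.68, k = 0.00499 s⁻¹)

Over the first 6.0 min, cedar held 3.57 mM of first end groups on average, less than the 9.77 mM in alder. After its feed ended, the clock gave cedar 15 points, while side product went from 31.0% to 45.4%.

10. A neighbour of cedar has 3.8 mM of first end groups. I took τ as inverse to that charge, which gave 2.29 min. Holding its end values, a = 34.4% and l = 19.9%, over 8.0 min gave 23.9%; the computed result is 18.7%.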